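All runs were generated by integration with constants of no real substance, and the scatter is random.

| flask | free monomer | initiator | remark | time |
|---|---|---|---|---|
| spring | 2 M | 0.044 mol% | run made earlier |  |
| winter | 2 M | 0.12 mol% | run made earlier |  |
| grey | 2.0 M | 0.2 mol% |  | 50 min |
| red | 2.0 M | 0.06 mol% |  | 50 min |

| run | time / min | monomer in chains / % | free monomer / % |
|---|---|---|---|
| spring | 3.00 | 9 | 95 |
| spring | 8.00 | 18 | 83 |
| spring | 15.0 | 28 | 71 |
| spring | 25.0 | 44 | 57 |
| spring | 40.0 | 56 | 42 |
| winter | 8.00 | 26 | 75 |
| winter | 15.0 | 41 | 59 |
| winter | 20.0 | 53 | 49 |
| winter | 30.0 | 64 | 35 |
| winter | 40.0 | 77 | 26 |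

(each reading ± 1.5 percentage points)

- the average divides the monomer in chains by the number of chains, living and dead together; two radicals that join make one chain
- the earlier runs do not show the number of chains; that part of a forecast is a guess

1. which of the two ends with the longer chains by the average number of monomer units in a chain (living and dead chains, two that joined counted as one) ("neither" if they lie within 10%) (grey / red / neither)
2. average number of monomer units in a chain (living and dead chains, two that joined counted as one) at the end, grey
3. average number of monomer units in a chain (living and dead chains, two that joined counted as one) at the end, red

At 0.0357 min⁻¹ up to 20.0 min and 0.0317 min⁻¹ from there to 40.0 min, the pseudo-first-order slope of free monomer in the winter run bends a little, and that bend is the reading to watch. At 40.0 min the log loss in the winter run stands 1.55 times that of the spring run, and the root of the loading ratio is 1.65, so the slope is taken to follow the root of the initiator present. Scaling the winter slope this way gives the share X of free monomer in chains at 50 min: 88.6% for grey and 69.6% for red.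

Two radicals that join make one chain, so one initiator spent is counted as one chain. The length is then L = X/(wφ), with w the initiator per free monomer charged and φ the share of charged initiator spent.

One extreme has φ equal to one: grey gives 443 and red 1160. The other has initiator that stays whole: the slope shows no bend and L has no ceiling. The bend places the flask between them. The later slope stands at 0.888 of the earlier one; read as the root of the initiator falling to that fraction across 20.0 min, this gives a decay constant of 0.0118 min⁻¹ and a half-life of 58.6 min, longer than the 50 min of grey and red. This is a rough reading, with a scatter of 1.5 percentage points on a reading of 26%. By 50 min the spent share is φ = 44.7%, taken as the same in grey and red. My reckoning is 992 for grey and 2600 for red, longer in red.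

The forecast says red, with 5400 for grey and 14000 for red, and guesses 8 per cent where this reckoning has φ: “The ratio of about 2.7 is firm; the absolute values are guesses.”

The flasks give 1020 for grey and 2670 for red, so red ends longer.

    initiator → 2 initiating radical (k = 1.90 × 10⁻⁴ s⁻¹)
    2 growing radical → dead chain (k = 8.00 × 10⁸ L mol⁻¹ s⁻¹)
    free monomer + growing radical → monomer in chains + growing radical, rate k3*[growing radical]*[free monomer] (k = 27000 L mol⁻¹ s⁻¹)
    free monomer → decomposition product (k = 4.50 × 10⁻⁷ s⁻¹)
    free monomer + initiating radical → growing radical + monomer in chains (k = 5.80 × 10⁵ L mol⁻¹ s⁻¹)

A neighbouring flask, like red but with 0.24 mol% of initiator, takes the same reckoning. The root scaling gives X = 90.8%, and with φ unchanged L = 846. That flask keeps 9.2% of its free monomer and 57% of its initiator, and ends at 871.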